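# Kanzonol T by late construction of ring A on a 4‑pyranone: synthesis design

## The problem

Kanzonol T (19) is an isoflavone with three distinct parts. Ring A is a phloroglucinol‑type ring with a 3‑hydroxy‑3‑methylbutyl chain at C6 between the 5‑ and 7‑hydroxyls. Ring C is the 4‑pyranone. Ring B is a resorcinol with a free 2'‑hydroxyl and a 2,2‑dimethylpyran fused angularly at C3'/C4'.

The molecule has no stereocentre, so the difficulties are regiochemistry and functional‑group tolerance. A C‑alkylated phloroglucinol ketone can close ring C through either ortho hydroxyl and so give the 6‑ or the 8‑alkyl isoflavone. Any route that starts from an intact ring A must therefore tell three phenolic oxygens apart. On ring B the pyran must be fused at the carbon between the two oxygens while the 2'‑oxygen stays free.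

Three groups are fragile. The tertiary alcohol lies next to two phenols and closes to a dimethylchroman (or dehydrates) under acid. The chromene olefin rules out hydrogenolysis, strong acid and electrophilic oxidants. The final deprotection must therefore be neutral.

The enabling feature is that C7, C6 and the side chain up to the tertiary oxygen form an unbroken string C(=O)–CH2–CH2–CH2–CMe2–O. This is the δ‑lactone 16 opened at its acyl–oxygen bond. The two remaining ring A carbons, C8 and C5, correspond to a methyl group and an ester carbon on neighbouring positions of a 4‑pyranone that already is ring C (compound 12).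

## Retrosynthesis

**19 from 18.** The last bond to be cut is the O–allyl bond at the 2'‑oxygen. Methoxymethyl or other acetal groups would need acid, which closes the chroman. Benzyl would need hydrogen, which saturates the chromene. The allyl ether survives strong amide base and leaves under neutral conditions with zerovalent palladium. The forward step requires that an external amine captures the allyl unit faster than the electron‑rich ring A does.

**18 from 12 and 16.** Ring A is opened at C7–C8 and C5–C6. The neighbouring cuts through ring C (C2–O1/C3–C4, O1–C8a/C4–C4a, or the C3–C1' biaryl bond) all leave a complete ring A fragment, on which the chain must be placed and three oxygens differentiated. Cutting ring A instead makes the 6‑alkyl pattern a matter of connectivity and removes every ring A protecting group. Pyranone 12 already carries rings B and C, and lactone 16 is a seven‑carbon commodity‑type building block. The forward reaction must deprotonate only the 2‑methyl group of 12, acylate at carbon, and then close the ring by a second acylation through carbon and not oxygen.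

**12 from 10.** The pyranone is cut at its O1–C6 and C5=C6 bonds (pyranone numbering), which removes the C6 methine as a formyl‑level one‑carbon unit and exposes tricarbonyl compound 10. The alternative, joining ring B to a halopyranone by cross‑coupling, needs a regiodefined ring B organometallic and exposes the allyl ether to zerovalent palladium too early. The forward condensation must take place at the benzylic methylene of 10 and not at the acetyl methyl, via enaminone 11.

**10 from 7 and 8.** The bond between the arylacetyl carbonyl and C2 of the acetoacetate is cut, giving arylacetic acid 7 and commercial methyl acetoacetate 8. The forward step is a C‑acylation of a chelated β‑keto ester by acid chloride 9. It requires carbon selectivity and a base too weak to turn 9 into a ketene.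

**7 from 4.** The carboxyl carbon is removed: 7 derives from aldehyde 4 by one‑carbon homologation through enol ether 5 and arylacetaldehyde 6. The route passes through an aldehyde because the formyl group controls the regiochemistry of the chromene annulation one stage earlier. An arylacetic acid starting material would lack that control element.

**4 from 1 and 2.** The allyl ether is cut to phenol 3. The pyran ring of 3 is then cut at the aryl–C4 and O1–C2 bonds (chromene numbering), leading to 2,4‑dihydroxybenzaldehyde 1 and 3‑methylbut‑2‑enal 2. The forward annulation must occur at the carbon between the two oxygens and close through the oxygen that is not chelated to the aldehyde.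

**16 from 13.** Both C–CH3 bonds are cut, leading to glutaric anhydride 13. The forward reaction adds two methyl nucleophiles to one carbonyl group, through keto carboxylate 14 and hydroxy acid 15, and the tertiary alcohol lactonises.

## Roads not taken

**Alternative 1:** Ring C is cut at C3–C4 and O1–C2. This leads to ring A salicylaldehyde A2 and ring B aryl(trimethylsilyl)alkyne A3.

- **Forward key step:** [Cp*RhCl2]2 (trivalent rhodium) with Cu(OAc)2 (divalent copper) as oxidant would activate the formyl C–H bond under direction of the ortho phenoxide, insert the alkyne and form the C–O bond. The product is the 2‑silyl isoflavone A1. Fluoride would then remove the C2 silyl group and the three silyl ethers to give 19.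
- **Merits:** The reaction class is established for salicylaldehydes and internal alkynes. It joins two fully elaborated halves in one step. The silyl group is a reasonable device for placing the aryl group at C3.
- **Weak points:** A2 is a phloroglucinol aldehyde in which the hydroxyl para to the chain must stay free while the two flanking ones are silylated. This is the same three‑oxygen differentiation that makes the target hard. The insertion regiochemistry rests on silyl outcompeting a doubly ortho‑substituted aryl group. The oxidant, the heat and the electrophilic metal all meet the chromene olefin and the free tertiary alcohol.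
- **Comparison:** This road has better precedent for the key bond formation and at least equal convergence. The chosen plan offers in return a ring A with no protecting group, a 6‑alkyl pattern that cannot come out wrong, and inexpensive main‑group reagents. It pays for this with an untested cascade.

**Alternative 2:** Ring B is cut at C1'–C6' and C2'–C3'. This leads to pyranopyranone A5 as diene and the chromone‑bound siloxyalkyne A6 as dienophile.

- **Forward key step:** A [4+2] cycloaddition of the 2‑pyranone unit of A5 with the alkyne of A6, followed by cycloreversion with loss of the lactone bridge, would give the fully silylated isoflavone A4. Fluoride would finish the synthesis.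
- **Merits:** The 2'‑oxygen, the angular pyran and the biaryl bond of ring B are all fixed by connectivity. The polarity of the partners matches the required orientation: the alkyne carbon remote from oxygen pairs with the electrophilic C6 of the pyranone. A5 is a simple bicycle.
- **Weak points:** The 4‑alkoxy‑2‑pyranone is an electron‑rich, sluggish diene. Its reacting terminus is fully substituted and must bond to a carbon carrying a triisopropylsilyloxy group. Forcing temperatures are expected, at which silyl ynol ethers rearrange and 2H‑pyrans can ring‑open. A6 requires the complete ring A/ring C chromone, so the 6‑alkyl problem is still unsolved, and it carries silyl groups of three kinds plus an ynol ether.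
- **Comparison:** For ring B regiochemistry this road is formally safer than relying on a selective chromenylation. That selectivity is, however, well established for aldehyde 1. The chosen plan builds the delicate ring A last, under conditions the other groups tolerate, and in fewer operations.

**Alternative 3:** Ring C is cut at O1–C8a and C4–C4a. Ring A then comes from the silyl triflate A8 and ring B from formylacetate A9.

- **Forward key step:** CsF would strip the silyl group and the triflate from A8. The enolate oxygen of A9 would add to the ring carbon that bore the triflate, and the aryl anion formed next to the alkoxy group would close onto the ester. The product is the tris‑methoxymethyl ether A7.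
- **Merits:** The conditions are mild and need only fluoride. The union is convergent. The alkoxy group flanking the reactive ring A position should steer the oxygen to the correct carbon. A9 belongs to the same arylacetate series that the chosen route also prepares.
- **Weak points:** The enolate can react through carbon, which inserts the ring A unit into the C–C bond of the β‑dicarbonyl. A8 is a pentasubstituted benzene with differentiated oxygens. The decisive weakness is that the three methoxymethyl ethers must be removed with acid, the condition under which the tertiary alcohol closes onto a neighbouring phenol and the chromene is at risk.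
- **Comparison:** A mild, convergent ring C closure is a real advantage over an untested cascade. The chosen plan offers in return a neutral final deprotection, no ring A protecting groups and much simpler fragments.

Key step: step 9

## Route

Remark on the chemistry: compounds 10, 11 and 17 are written in one keto form although they should exist largely as chelated enols or enolates. Enol ether 5 is carried as an E/Z mixture because its geometry is erased in step 4. The target has no stereocentre, so no step has to set or preserve configuration.

Step 1
Reactants: 1 2,4-dihydroxybenzaldehyde; 2 3-methylbut-2-enal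
Product: 3 5-hydroxy-2,2-dimethyl-2H-chromene-6-carbaldehyde
Conditions: pyridine, 120 °C
Reagents that add atoms: none
Why: Base‑mediated chromenylation (Knoevenagel‑type C‑alkylation at the carbon between the two oxygens, loss of water, oxa‑6π electrocyclisation); the 2‑hydroxyl is held in a hydrogen bond to the aldehyde, so the 4‑oxygen closes the pyran and the angular chromene should form.

Step 2
Reactants: 3 5-hydroxy-2,2-dimethyl-2H-chromene-6-carbaldehyde
Product: 4 5-(allyloxy)-2,2-dimethyl-2H-chromene-6-carbaldehyde
Conditions: allyl bromide, K2CO3, DMF, 50 °C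
Reagents that add atoms: allyl bromide, C=CCBr
Why: Williamson ether synthesis; the chelated phenol is alkylated readily in a dipolar aprotic solvent, and the allyl ether is stable to strong amide base but cleavable under neutral conditions.

Step 3
Reactants: 4 5-(allyloxy)-2,2-dimethyl-2H-chromene-6-carbaldehyde
Product: 5 5-(allyloxy)-6-(2-methoxyvinyl)-2,2-dimethyl-2H-chromene (E/Z mixture)
Conditions: Ph3P(CH2OMe)Cl, KOtBu, THF, 0 °C → rt
Reagents that add atoms: (methoxymethyl)triphenylphosphonium chloride, COC[P+](c1ccccc1)(c1ccccc1)c1ccccc1.[Cl-]
Why: Wittig methoxymethylenation of a non‑enolisable aryl aldehyde; the ylide is formed before the aldehyde is added, so the allyl ether meets little free alkoxide.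

Step 4
Reactants: 5 5-(allyloxy)-6-(2-methoxyvinyl)-2,2-dimethyl-2H-chromene
Product: 6 2-[5-(allyloxy)-2,2-dimethyl-2H-chromen-6-yl]acetaldehyde
Conditions: 2 M aq. HCl, THF, rt
Reagents that add atoms: water, O
Why: Acid hydrolysis of an enol ether through its oxocarbenium ion; the enol ether protonates far more readily than the chromene styrene, and the aldehyde is taken on without storage.

Step 5
Reactants: 6 2-[5-(allyloxy)-2,2-dimethyl-2H-chromen-6-yl]acetaldehyde
Product: 7 2-[5-(allyloxy)-2,2-dimethyl-2H-chromen-6-yl]acetic acid
Conditions: NaClO2, NaH2PO4, 2-methylbut-2-ene, tBuOH/H2O, 0 °C → rt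
Reagents that add atoms: sodium chlorite, [Na+].[O-]Cl=O
Why: Pinnick oxidation; the olefin scavenger removes hypochlorous acid before it can chlorinate the chromene or allyl double bonds.

Step 6
Reactants: 7 2-[5-(allyloxy)-2,2-dimethyl-2H-chromen-6-yl]acetic acid; 8 methyl acetoacetate
Product: 10 methyl 2-acetyl-4-[5-(allyloxy)-2,2-dimethyl-2H-chromen-6-yl]-3-oxobutanoate, via arylacetyl chloride 9 (not isolated)
Conditions: (COCl)2, DMF (cat.), CH2Cl2, 0 °C; evaporate; then 8, MgCl2, pyridine, CH2Cl2, 0 °C → rt
Reagents that add atoms: none
Why: C‑acylation of the magnesium chelate of a β‑keto ester by an acid chloride (soft enolisation); chelation directs the acyl group to carbon, and pyridine is too weak a base to convert 9 into a ketene.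

Step 7
Reactants: 10 methyl 2-acetyl-4-[5-(allyloxy)-2,2-dimethyl-2H-chromen-6-yl]-3-oxobutanoate
Product: 12 methyl 5-[5-(allyloxy)-2,2-dimethyl-2H-chromen-6-yl]-2-methyl-4-oxo-4H-pyran-3-carboxylate, via enaminone 11 (not isolated)
Conditions: Me2NCH(OMe)2, toluene, 80 °C; then AcOH, 60 °C
Reagents that add atoms: N,N-dimethylformamide dimethyl acetal, COC(OC)N(C)C
Why: Enaminone formation at the benzylic methylene, the only CH2 activated by both an aryl ring and a carbonyl group, followed by addition–elimination of the acetyl enol oxygen with loss of dimethylamine; this is the pyranone counterpart of the deoxybenzoin/formamide acetal isoflavone synthesis.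

Step 8
Reactants: 13 glutaric anhydride
Product: 16 6,6-dimethyltetrahydro-2H-pyran-2-one, via bromomagnesium 5-oxohexanoate 14 (not isolated), via 5-hydroxy-5-methylhexanoic acid 15 (not isolated)
Conditions: MeMgBr (2.2 equiv), THF, −78 → 0 °C; then 2 M aq. HCl, rt
Reagents that add atoms: methylmagnesium bromide, C[Mg]Br
Why: Grignard addition; the first equivalent opens the anhydride to 14, whose carboxylate is inert, the second adds to the ketone, and acidification gives 15, which lactonises readily with the help of the gem‑dimethyl group.

Step 9
Reactants: 12 methyl 5-[5-(allyloxy)-2,2-dimethyl-2H-chromen-6-yl]-2-methyl-4-oxo-4H-pyran-3-carboxylate; 16 6,6-dimethyltetrahydro-2H-pyran-2-one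
Product: 18 3-[5-(allyloxy)-2,2-dimethyl-2H-chromen-6-yl]-5,7-dihydroxy-6-(3-hydroxy-3-methylbutyl)-4H-chromen-4-one (2'-O-allyl Kanzonol T), via keto ester 17 (not isolated)
Conditions: LiN(SiMe3)2 (4 equiv), THF, −78 °C; then 16, −78 → 0 °C; then 45 °C; aq. NH4Cl
Reagents that add atoms: none
Why: Proposed new method: LiN(SiMe3)2 removes a proton from the 2‑methyl group of 12, which is vinylogous to both the ring carbonyl and the ester, and the extended enolate attacks the carbonyl of 16 through its terminal carbon (future C8); the tetrahedral adduct collapses with acyl–oxygen cleavage to the lithium alkoxide of 17, whose acidic C8 methylene takes up a second equivalent of base. With excess base and gentle warming the ketone enolises toward C6, and this carbon attacks the ester carbon (future C5) in a 6‑(enolendo)‑exo‑trig Dieckmann closure, a favoured mode, expelling methoxide. The resulting cyclohexane‑1,3‑dione fused to the pyranone tautomerises to the aromatic 5,7‑diol, and deprotonation of this resorcinol makes the closure irreversible. The closest known reaction types are the lateral Claisen acylation of metalated 2‑methyl‑4‑pyranones and 2‑methylchromones and the Claisen cyclisation of 2‑(2‑oxoalkyl) aryl esters to resorcinols in polyketide‑style syntheses; their combination in one flask, with a lactone as acyl donor on a pyranone ester, is not known. No stereocentre is formed. The step needs lateral deprotonation and C‑acylation to win over conjugate addition at the unsubstituted pyranone carbon (future C2) and over enolisation of the lactone: the methyl group is the most acidic site, the hindered silylamide is a poor nucleophile, the twisted ortho‑disubstituted ring B shields the neighbouring CH, and the dienolate is fully formed before 16 is added. It also needs carbon and not oxygen to close onto the ester: O‑acylation would give an enol lactone that methoxide can reopen, whereas C‑acylation is drained by aromatisation. Because one lactone supplies C6, C7, the chain and its tertiary alkoxide, the 6‑alkyl pattern follows from connectivity and ring A needs no protecting group.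

Step 10
Reactants: 18 3-[5-(allyloxy)-2,2-dimethyl-2H-chromen-6-yl]-5,7-dihydroxy-6-(3-hydroxy-3-methylbutyl)-4H-chromen-4-one
Product: 19 5,7-dihydroxy-3-(5-hydroxy-2,2-dimethyl-2H-chromen-6-yl)-6-(3-hydroxy-3-methylbutyl)-4H-chromen-4-one (Kanzonol T)
Conditions: Pd(PPh3)4 (5 mol %), morpholine (10 equiv), THF, rt
Reagents that add atoms: none
Why: Tsuji–Trost‑type deallylation; zerovalent palladium ionises the aryl allyl ether to a π‑allyl complex and the phenoxide, and excess morpholine captures the allyl unit under neutral conditions that leave the tertiary alcohol, the chromene and the isoflavone untouched.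

## Compound list

1 | 2,4-dihydroxybenzaldehyde | O=Cc1ccc(O)cc1O | starting material
2 | 3-methylbut-2-enal | CC(C)=CC=O | starting material
3 | 5-hydroxy-2,2-dimethyl-2H-chromene-6-carbaldehyde | O=Cc1ccc2OC(C)(C)C=Cc2c1O | intermediate
4 | 5-(allyloxy)-2,2-dimethyl-2H-chromene-6-carbaldehyde | O=Cc1ccc2OC(C)(C)C=Cc2c1OCC=C | intermediate
5 | 5-(allyloxy)-6-(2-methoxyvinyl)-2,2-dimethyl-2H-chromene (E/Z mixture) | COC=Cc1ccc2OC(C)(C)C=Cc2c1OCC=C | intermediate
6 | 2-[5-(allyloxy)-2,2-dimethyl-2H-chromen-6-yl]acetaldehyde | O=CCc1ccc2OC(C)(C)C=Cc2c1OCC=C | intermediate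
7 | 2-[5-(allyloxy)-2,2-dimethyl-2H-chromen-6-yl]acetic acid | OC(=O)Cc1ccc2OC(C)(C)C=Cc2c1OCC=C | intermediate
8 | methyl acetoacetate | COC(=O)CC(C)=O | starting material
9 | 2-[5-(allyloxy)-2,2-dimethyl-2H-chromen-6-yl]acetyl chloride (formed in the flask) | ClC(=O)Cc1ccc2OC(C)(C)C=Cc2c1OCC=C | intermediate
10 | methyl 2-acetyl-4-[5-(allyloxy)-2,2-dimethyl-2H-chromen-6-yl]-3-oxobutanoate | COC(=O)C(C(C)=O)C(=O)Cc1ccc2OC(C)(C)C=Cc2c1OCC=C | intermediate
11 | methyl 2-acetyl-4-[5-(allyloxy)-2,2-dimethyl-2H-chromen-6-yl]-5-(dimethylamino)-3-oxopent-4-enoate (formed in the flask) | COC(=O)C(C(C)=O)C(=O)C(=CN(C)C)c1ccc2OC(C)(C)C=Cc2c1OCC=C | intermediate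
12 | methyl 5-[5-(allyloxy)-2,2-dimethyl-2H-chromen-6-yl]-2-methyl-4-oxo-4H-pyran-3-carboxylate | COC(=O)c1c(C)occ(-c2ccc3OC(C)(C)C=Cc3c2OCC=C)c1=O | intermediate
13 | glutaric anhydride | O=C1CCCC(=O)O1 | starting material
14 | bromomagnesium 5-oxohexanoate (formed in the flask) | CC(=O)CCCC(=O)[O-].[Mg+2].[Br-] | intermediate
15 | 5-hydroxy-5-methylhexanoic acid (formed in the flask) | CC(C)(O)CCCC(=O)O | intermediate
16 | 6,6-dimethyltetrahydro-2H-pyran-2-one | CC1(C)CCCC(=O)O1 | intermediate
17 | methyl 5-[5-(allyloxy)-2,2-dimethyl-2H-chromen-6-yl]-2-(6-hydroxy-6-methyl-2-oxoheptyl)-4-oxo-4H-pyran-3-carboxylate (formed in the flask as its lithium salt) | COC(=O)c1c(CC(=O)CCCC(C)(C)O)occ(-c2ccc3OC(C)(C)C=Cc3c2OCC=C)c1=O | intermediate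
18 | 3-[5-(allyloxy)-2,2-dimethyl-2H-chromen-6-yl]-5,7-dihydroxy-6-(3-hydroxy-3-methylbutyl)-4H-chromen-4-one (2'-O-allyl Kanzonol T) | CC(C)(O)CCc1c(O)cc2occ(-c3ccc4OC(C)(C)C=Cc4c3OCC=C)c(=O)c2c1O | intermediate
19 | 5,7-dihydroxy-3-(5-hydroxy-2,2-dimethyl-2H-chromen-6-yl)-6-(3-hydroxy-3-methylbutyl)-4H-chromen-4-one (Kanzonol T) | CC(C)(O)CCc1c(O)cc2occ(-c3ccc4c(c3O)C=CC(C)(C)O4)c(=O)c2c1O | target

## Step count and least certain steps

Total: 10 steps. Longest linear sequence: 9 steps (steps 1–7, 9 and 10). Step 8 is a one‑step side branch.

**Step 9 (key step, the step carrying the new‑method label).**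
- **What may go wrong:** The most likely failure is stalling after the first acylation. The stabilised dienolate may add sluggishly to the lactone or take a proton from it. The second enolisation toward C6 may be too unfavourable with the silylamide. The uncyclised keto ester would then lactonise through its enol oxygen on work‑up. Conjugate addition and ring opening at the unsubstituted pyranone carbon is a further possibility.
- **Fallback:** The two bond formations are separated, with an acyclic, protected acyl donor, so that each rests on its own precedent. The fallback sets out from 16 and 12 and returns at 18. Lactone 16 is opened with MeNH(OMe)·HCl and AlMe3 to 5-hydroxy-N-methoxy-N,5-dimethylhexanamide F1. The tertiary alcohol is silylated with Et3SiOTf and 2,6‑lutidine to give N-methoxy-N,5-dimethyl-5-(triethylsilyloxy)hexanamide F2. The dienolate of 12 (LiN(SiMe3)2, THF, −78 °C) is acylated by F2 in a lateral Claisen condensation, and the chelated adduct releases the isolable keto ester methyl 5-[5-(allyloxy)-2,2-dimethyl-2H-chromen-6-yl]-2-[6-methyl-2-oxo-6-(triethylsilyloxy)heptyl]-4-oxo-4H-pyran-3-carboxylate F3. In a separate operation KOtBu in THF effects the Claisen cyclisation and aromatisation to 3-[5-(allyloxy)-2,2-dimethyl-2H-chromen-6-yl]-5,7-dihydroxy-6-[3-methyl-3-(triethylsilyloxy)butyl]-4H-chromen-4-one F4. Bu4NF in THF then removes the silyl group and gives 18.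

**Step 7 (pyranone formation).**
- **What may go wrong:** The tricarbonyl compound may undergo retro‑Claisen cleavage by the dimethylamine and methanol that the reagent liberates. Condensation may also occur at the acetyl methyl instead of the benzylic methylene. C‑acylation in step 6 can suffer from ketene formation as well.
- **Fallback:** The one‑carbon unit is installed before the acetoacetate. The fallback sets out from 7, bypasses steps 6 and 7, and returns at 12. Acid 7 is esterified (MeI, K2CO3, DMF) to methyl 2-[5-(allyloxy)-2,2-dimethyl-2H-chromen-6-yl]acetate F5. This is formylated (HCO2Me, NaH, THF) to methyl 2-[5-(allyloxy)-2,2-dimethyl-2H-chromen-6-yl]-3-hydroxyacrylate F6, and O‑methylated (Me2SO4, K2CO3, acetone) to methyl 2-[5-(allyloxy)-2,2-dimethyl-2H-chromen-6-yl]-3-methoxyacrylate F7. Saponification (LiOH, THF/H2O) gives 2-[5-(allyloxy)-2,2-dimethyl-2H-chromen-6-yl]-3-methoxyacrylic acid F8. Oxalyl chloride converts it into 2-[5-(allyloxy)-2,2-dimethyl-2H-chromen-6-yl]-3-methoxyacryloyl chloride F9. F9 acylates 8 under MgCl2/pyridine to methyl 2-acetyl-4-[5-(allyloxy)-2,2-dimethyl-2H-chromen-6-yl]-5-methoxy-3-oxopent-4-enoate F10. Warming F10 in AcOH closes the ring with loss of methanol and gives 12.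

**Step 4 (enol ether hydrolysis).**
- **What may go wrong:** The electron‑rich arylacetaldehyde may self‑condense under acid. The chromene olefin may hydrate or dimerise during the hydrolysis. The subsequent oxidation then starts from degraded material.
- **Fallback:** The aldehyde oxidation level is avoided altogether. The fallback sets out from 4, bypasses steps 3–5, and returns at 7. A Van Leusen reductive cyanation of 4 (TosMIC, KOtBu, DME, −30 °C; then MeOH, reflux) gives 2-[5-(allyloxy)-2,2-dimethyl-2H-chromen-6-yl]acetonitrile F11. Basic hydrolysis (NaOH, EtOH/H2O, reflux; then acidification) gives 7.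

**Step 10 (deallylation).**
- **What may go wrong:** The π‑allyl palladium intermediate may transfer the allyl group to the nucleophilic ring A (C8 or the 7‑oxygen) in competition with morpholine. The amine may also attack C2 of the isoflavone.
- **Fallback:** The allyl group is removed before ring A exists and replaced by a fluoride‑labile group. The fallback sets out from 12 and returns at 19. Pd(PPh3)4 and morpholine convert 12 into methyl 5-(5-hydroxy-2,2-dimethyl-2H-chromen-6-yl)-2-methyl-4-oxo-4H-pyran-3-carboxylate F12. Silylation (tBuMe2SiCl, imidazole, DMF) gives methyl 5-[5-(tert-butyldimethylsilyloxy)-2,2-dimethyl-2H-chromen-6-yl]-2-methyl-4-oxo-4H-pyran-3-carboxylate F13. F13 is carried through the conditions of step 9 with 16 to 3-[5-(tert-butyldimethylsilyloxy)-2,2-dimethyl-2H-chromen-6-yl]-5,7-dihydroxy-6-(3-hydroxy-3-methylbutyl)-4H-chromen-4-one F14. Bu4NF in THF then gives 19.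

## Further compounds

F1 | step 9 | 5-hydroxy-N-methoxy-N,5-dimethylhexanamide | CON(C)C(=O)CCCC(C)(C)O
F2 | step 9 | N-methoxy-N,5-dimethyl-5-(triethylsilyloxy)hexanamide | CON(C)C(=O)CCCC(C)(C)O[Si](CC)(CC)CC
F3 | step 9 | methyl 5-[5-(allyloxy)-2,2-dimethyl-2H-chromen-6-yl]-2-[6-methyl-2-oxo-6-(triethylsilyloxy)heptyl]-4-oxo-4H-pyran-3-carboxylate | COC(=O)c1c(CC(=O)CCCC(C)(C)O[Si](CC)(CC)CC)occ(-c2ccc3OC(C)(C)C=Cc3c2OCC=C)c1=O
F4 | step 9 | 3-[5-(allyloxy)-2,2-dimethyl-2H-chromen-6-yl]-5,7-dihydroxy-6-[3-methyl-3-(triethylsilyloxy)butyl]-4H-chromen-4-one | CC(C)(O[Si](CC)(CC)CC)CCc1c(O)cc2occ(-c3ccc4OC(C)(C)C=Cc4c3OCC=C)c(=O)c2c1O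
F5 | step 7 | methyl 2-[5-(allyloxy)-2,2-dimethyl-2H-chromen-6-yl]acetate | COC(=O)Cc1ccc2OC(C)(C)C=Cc2c1OCC=C
F6 | step 7 | methyl 2-[5-(allyloxy)-2,2-dimethyl-2H-chromen-6-yl]-3-hydroxyacrylate | COC(=O)C(=CO)c1ccc2OC(C)(C)C=Cc2c1OCC=C
F7 | step 7 | methyl 2-[5-(allyloxy)-2,2-dimethyl-2H-chromen-6-yl]-3-methoxyacrylate | COC=C(C(=O)OC)c1ccc2OC(C)(C)C=Cc2c1OCC=C
F8 | step 7 | 2-[5-(allyloxy)-2,2-dimethyl-2H-chromen-6-yl]-3-methoxyacrylic acid | COC=C(C(=O)O)c1ccc2OC(C)(C)C=Cc2c1OCC=C
F9 | step 7 | 2-[5-(allyloxy)-2,2-dimethyl-2H-chromen-6-yl]-3-methoxyacryloyl chloride | COC=C(C(=O)Cl)c1ccc2OC(C)(C)C=Cc2c1OCC=C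
F10 | step 7 | methyl 2-acetyl-4-[5-(allyloxy)-2,2-dimethyl-2H-chromen-6-yl]-5-methoxy-3-oxopent-4-enoate | COC=C(C(=O)C(C(C)=O)C(=O)OC)c1ccc2OC(C)(C)C=Cc2c1OCC=C
F11 | step 4 | 2-[5-(allyloxy)-2,2-dimethyl-2H-chromen-6-yl]acetonitrile | N#CCc1ccc2OC(C)(C)C=Cc2c1OCC=C
F12 | step 10 | methyl 5-(5-hydroxy-2,2-dimethyl-2H-chromen-6-yl)-2-methyl-4-oxo-4H-pyran-3-carboxylate | COC(=O)c1c(C)occ(-c2ccc3OC(C)(C)C=Cc3c2O)c1=O
F13 | step 10 | methyl 5-[5-(tert-butyldimethylsilyloxy)-2,2-dimethyl-2H-chromen-6-yl]-2-methyl-4-oxo-4H-pyran-3-carboxylate | COC(=O)c1c(C)occ(-c2ccc3OC(C)(C)C=Cc3c2O[Si](C)(C)C(C)(C)C)c1=O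
F14 | step 10 | 3-[5-(tert-butyldimethylsilyloxy)-2,2-dimethyl-2H-chromen-6-yl]-5,7-dihydroxy-6-(3-hydroxy-3-methylbutyl)-4H-chromen-4-one | CC(C)(O)CCc1c(O)cc2occ(-c3ccc4OC(C)(C)C=Cc4c3O[Si](C)(C)C(C)(C)C)c(=O)c2c1O
A1 | alternative 1 | 3-[5-(tert-butyldimethylsilyloxy)-2,2-dimethyl-2H-chromen-6-yl]-5,7-bis(tert-butyldimethylsilyloxy)-6-(3-hydroxy-3-methylbutyl)-2-(trimethylsilyl)-4H-chromen-4-one | CC(C)(O)CCc1c(O[Si](C)(C)C(C)(C)C)cc2oc([Si](C)(C)C)c(-c3ccc4OC(C)(C)C=Cc4c3O[Si](C)(C)C(C)(C)C)c(=O)c2c1O[Si](C)(C)C(C)(C)C
A2 | alternative 1 | 2,4-bis(tert-butyldimethylsilyloxy)-6-hydroxy-3-(3-hydroxy-3-methylbutyl)benzaldehyde | O=Cc1c(O)cc(O[Si](C)(C)C(C)(C)C)c(CCC(C)(C)O)c1O[Si](C)(C)C(C)(C)C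
A3 | alternative 1 | tert-butyl{[2,2-dimethyl-6-(trimethylsilylethynyl)-2H-chromen-5-yl]oxy}dimethylsilane | C[Si](C)(C)C#Cc1ccc2OC(C)(C)C=Cc2c1O[Si](C)(C)C(C)(C)C
A4 | alternative 2 | 5,7-bis(tert-butyldimethylsilyloxy)-3-[2,2-dimethyl-5-(triisopropylsilyloxy)-2H-chromen-6-yl]-6-[3-methyl-3-(triethylsilyloxy)butyl]-4H-chromen-4-one | CC(C)(O[Si](CC)(CC)CC)CCc1c(O[Si](C)(C)C(C)(C)C)cc2occ(-c3ccc4OC(C)(C)C=Cc4c3O[Si](C(C)C)(C(C)C)C(C)C)c(=O)c2c1O[Si](C)(C)C(C)(C)C
A5 | alternative 2 | 2,2-dimethyl-2H,5H-pyrano[4,3-b]pyran-5-one | CC1(C)C=CC2=C(O1)C=COC2=O
A6 | alternative 2 | 5,7-bis(tert-butyldimethylsilyloxy)-6-[3-methyl-3-(triethylsilyloxy)butyl]-3-[(triisopropylsilyloxy)ethynyl]-4H-chromen-4-one | CC(C)(O[Si](CC)(CC)CC)CCc1c(O[Si](C)(C)C(C)(C)C)cc2occ(C#CO[Si](C(C)C)(C(C)C)C(C)C)c(=O)c2c1O[Si](C)(C)C(C)(C)C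
A7 | alternative 3 | 6-(3-hydroxy-3-methylbutyl)-5,7-bis(methoxymethoxy)-3-[5-(methoxymethoxy)-2,2-dimethyl-2H-chromen-6-yl]-4H-chromen-4-one | CC(C)(O)CCc1c(OCOC)cc2occ(-c3ccc4OC(C)(C)C=Cc4c3OCOC)c(=O)c2c1OCOC
A8 | alternative 3 | 4-(3-hydroxy-3-methylbutyl)-3,5-bis(methoxymethoxy)-2-(trimethylsilyl)phenyl trifluoromethanesulfonate | CC(C)(O)CCc1c(OCOC)cc(OS(=O)(=O)C(F)(F)F)c([Si](C)(C)C)c1OCOC
A9 | alternative 3 | methyl 2-[5-(methoxymethoxy)-2,2-dimethyl-2H-chromen-6-yl]-3-oxopropanoate | COC(=O)C(C=O)c1ccc2OC(C)(C)C=Cc2c1OCOC
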